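**Strategy.** The 21-membered ansa ring is opened at C9–C10 of the saturated C14 bridge (numbered from ring B) that links C-3 of the hydroquinone ring B to C-5 of the resorcinol ring A. These two methylene carbons lie far from both arenes, so each can be carried as the inner carbon of a terminal olefin. Ring-closing olefin metathesis of a tribenzyl-protected diaryl ether with a dec-9-enyl chain on ring B and a hex-5-enyl chain on ring A forms this bond and the macrocycle in one operation; a single hydrogenation then saturates the bridge and frees the three phenols. The diene arises by Ullmann coupling of two arenes alkylated by B-alkyl Suzuki reactions.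

Key step: step 7

Remark on the chemistry: the ring closure is expected to give macrocycle 15 as a mixture of E and Z olefin isomers. Its SMILES is therefore written without olefin geometry; both isomers converge in step 8.

**Step 1**
Reactants: 1 2,6-dibromohydroquinone (2,6-dibromobenzene-1,4-diol)
Product: 2 2,5-bis(benzyloxy)-1,3-dibromobenzene
Conditions: BnBr (2.3 equiv), K2CO3, DMF, 60 °C, argon
Reagents that add atoms: benzyl bromide, BrCc1ccccc1
Why: Williamson ether synthesis; both phenoxides, including the one flanked by two bromines, should be alkylated by the reactive benzylic halide, and exclusion of air keeps the hydroquinone from oxidising.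

**Step 2**
Reactants: 2 2,5-bis(benzyloxy)-1,3-dibromobenzene
Product: 5 2,5-bis(benzyloxy)-3-bromophenol, via aryllithium 3 (not isolated), via dimethyl arylboronate 4 (not isolated)
Conditions: n-BuLi (1.05 equiv), THF, −78 °C; B(OMe)3, −78 °C to rt; then AcOH, 30% aq. H2O2, 0 °C to rt
Reagents that add atoms: hydrogen peroxide, OO
Why: Bromine–lithium exchange followed by borylation and oxidation; the two bromines of 2 are equivalent, a second exchange would need a dianion and should not occur, and the C–B bond is oxidised to C–O with the benzyl ethers untouched.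

**Step 3**
Reactants: 5 2,5-bis(benzyloxy)-3-bromophenol; 6 deca-1,9-diene
Product: 8 2,5-bis(benzyloxy)-3-(dec-9-en-1-yl)phenol, via B-(dec-9-en-1-yl)-9-BBN 7 (not isolated)
Conditions: 6 (4 equiv), 9-BBN, THF, 0 °C to rt; then 5, Pd(OAc)2, SPhos (2-dicyclohexylphosphino-2′,6′-dimethoxybiphenyl), K3PO4, THF/H2O, 65 °C
Reagents that add atoms: none
Why: Anti-Markovnikov hydroboration of one end of the excess diene, then B-alkyl Suzuki–Miyaura coupling; the electron-rich biaryl phosphine should allow zerovalent palladium to insert into the hindered ortho-alkoxy bromide, and the primary alkyl group is transferred from boron in preference to the bicyclic secondary ones.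

**Step 4**
Reactants: 9 3-bromo-5-iodophenol
Product: 10 1-(benzyloxy)-3-bromo-5-iodobenzene
Conditions: BnBr, K2CO3, acetone, reflux
Reagents that add atoms: benzyl bromide, BrCc1ccccc1
Why: Williamson ether synthesis of an unhindered phenol; both aryl halides are inert to these conditions.

**Step 5**
Reactants: 10 1-(benzyloxy)-3-bromo-5-iodobenzene; 11 hexa-1,5-diene
Product: 13 1-(benzyloxy)-3-bromo-5-(hex-5-en-1-yl)benzene, via B-(hex-5-en-1-yl)-9-BBN 12 (not isolated)
Conditions: 11 (5 equiv), 9-BBN, THF, 0 °C to rt; then 10, Pd(dppf)Cl2, AsPh3, Cs2CO3, DMF/THF/H2O, rt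
Reagents that add atoms: none
Why: Hydroboration then B-alkyl Suzuki–Miyaura coupling; at room temperature zerovalent palladium should insert into the C–I bond much faster than into the C–Br bond, so the bromide is kept for step 6.

**Step 6**
Reactants: 8 2,5-bis(benzyloxy)-3-(dec-9-en-1-yl)phenol; 13 1-(benzyloxy)-3-bromo-5-(hex-5-en-1-yl)benzene
Product: 14 1-(benzyloxy)-3-[2,5-bis(benzyloxy)-3-(dec-9-en-1-yl)phenoxy]-5-(hex-5-en-1-yl)benzene
Conditions: CuI (10 mol %), N,N-dimethylglycine hydrochloride (30 mol %), Cs2CO3, 1,4-dioxane, 100 °C
Reagents that add atoms: none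
Why: Ullmann-type diaryl ether synthesis with an amino-acid ligand; the aryl bromide is unhindered, guaiacol-type ortho-alkoxy phenoxides are competent nucleophiles under these conditions, and benzyl ethers and terminal olefins should be left alone.

**Step 7**
Reactants: 14 1-(benzyloxy)-3-[2,5-bis(benzyloxy)-3-(dec-9-en-1-yl)phenoxy]-5-(hex-5-en-1-yl)benzene
Product: 15 tribenzyl-protected macrocyclic olefin (the 21-membered ring of the target with a C9=C10 double bond in the bridge, E/Z mixture)
Conditions: second-generation Grubbs catalyst RuCl2(H2IMes)(PCy3)(=CHPh) (2 × 5 mol %), 1,4-benzoquinone (20 mol %), CH2Cl2 (1 mM), 40 °C, slow addition of 14, argon sparge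
Reagents that add atoms: none
Why: The ruthenium benzylidene exchanges with one terminal olefin of 14 to give a ruthenium alkylidene, which adds across the second terminal olefin of the same molecule in a [2+2] cycloaddition; cycloreversion of the ruthenacyclobutane releases ethylene and leaves the C9=C10 double bond of the bridge (Chauvin mechanism). The closest known reaction type is macrocyclic ring-closing metathesis of α,ω-dienes to large carbocycles and cyclophanes. The single ring closed is the 21-membered ansa ring (fourteen bridge carbons, three atoms of each arene and the ether oxygen), formed by end-to-end union of two monosubstituted olefins, a mode with no geometric restriction at this ring size. No stereocentre is created, and the E/Z ratio of the new olefin is irrelevant because step 8 saturates it. The step needs ring closure to win over intermolecular metathesis and over olefin migration: high dilution with slow addition favours the intramolecular path and loss of ethylene drives it forward, the diaryl ether hinge between C-1 of ring A and C-1 of ring B holds both chains in one molecule, and 1,4-benzoquinone suppresses ruthenium hydride species that would shift the olefins and lead to ring-contracted homologues. Both olefins are unhindered terminal ones at least four methylenes from the arenes and are the only olefins present, so no other metathesis site competes.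

**Step 8**
Reactants: 15 tribenzyl-protected macrocyclic olefin
Product: 16 target macrocycle CNP0393720.0
Conditions: H2 (1 atm), 10% Pd/C, EtOAc/MeOH (degassed), rt; filtration under argon
Reagents that add atoms: none
Why: Heterogeneous catalytic hydrogenation should saturate the disubstituted olefin (both geometric isomers converge) and hydrogenolyse the three benzyl aryl ethers in the same operation; the diaryl ether is inert, and air is excluded to keep the hydroquinone from oxidising to the quinone.

**Compound list**

1 | 2,6-dibromohydroquinone (2,6-dibromobenzene-1,4-diol) | Oc1cc(Br)c(O)c(Br)c1 | starting material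
2 | 2,5-bis(benzyloxy)-1,3-dibromobenzene | Brc1cc(OCc2ccccc2)cc(Br)c1OCc1ccccc1 | intermediate
3 | [2,5-bis(benzyloxy)-3-bromophenyl]lithium | [Li]c1cc(OCc2ccccc2)cc(Br)c1OCc1ccccc1 | intermediate (not isolated)
4 | dimethyl [2,5-bis(benzyloxy)-3-bromophenyl]boronate | COB(OC)c1cc(OCc2ccccc2)cc(Br)c1OCc1ccccc1 | intermediate (not isolated)
5 | 2,5-bis(benzyloxy)-3-bromophenol | Oc1cc(OCc2ccccc2)cc(Br)c1OCc1ccccc1 | intermediate
6 | deca-1,9-diene | C=CCCCCCCC=C | starting material
7 | 9-(dec-9-en-1-yl)-9-borabicyclo[3.3.1]nonane | C=CCCCCCCCCB1C2CCCC1CCC2 | intermediate (not isolated)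
8 | 2,5-bis(benzyloxy)-3-(dec-9-en-1-yl)phenol | Oc1cc(OCc2ccccc2)cc(CCCCCCCCC=C)c1OCc1ccccc1 | intermediate
9 | 3-bromo-5-iodophenol | Oc1cc(Br)cc(I)c1 | starting material
10 | 1-(benzyloxy)-3-bromo-5-iodobenzene | Brc1cc(I)cc(OCc2ccccc2)c1 | intermediate
11 | hexa-1,5-diene | C=CCCC=C | starting material
12 | 9-(hex-5-en-1-yl)-9-borabicyclo[3.3.1]nonane | C=CCCCCB1C2CCCC1CCC2 | intermediate (not isolated)
13 | 1-(benzyloxy)-3-bromo-5-(hex-5-en-1-yl)benzene | Brc1cc(CCCCC=C)cc(OCc2ccccc2)c1 | intermediate
14 | 1-(benzyloxy)-3-[2,5-bis(benzyloxy)-3-(dec-9-en-1-yl)phenoxy]-5-(hex-5-en-1-yl)benzene | C=CCCCCc1cc(OCc2ccccc2)cc(Oc2cc(OCc3ccccc3)cc(CCCCCCCCC=C)c2OCc2ccccc2)c1 | intermediate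
15 | tribenzyl ether of the target with a C9=C10 double bond in the bridge (counted from ring B), E/Z mixture | c1ccccc1COc1cc2cc(c1)Oc1cc(OCc3ccccc3)cc(c1OCc1ccccc1)CCCCCCCCC=CCCCC2 | intermediate
16 | CNP0393720.0: 21-membered diaryl ether macrocycle with three free phenols and a saturated C14 bridge | Oc1cc2cc(c1)Oc1cc(O)cc(c1O)CCCCCCCCCCCCCC2 | target

**Step count and risks**

Total steps: 8. Longest linear sequence: 6 steps (steps 1, 2, 3, 6, 7, 8).

Steps most likely to fail:

Step 7. Intermolecular metathesis may build oligomers faster than the 21-membered ring closes, and olefin migration before closure would lead to ring-contracted material. The fallback sets out from diene 14. Oxidative cleavage of both terminal olefins (OsO4 cat., NaIO4, 2,6-lutidine, dioxane/H2O, rt) should give 9-{2,5-bis(benzyloxy)-3-[3-(benzyloxy)-5-(5-oxopentyl)phenoxy]phenyl}nonanal F1, whose two formyl carbons are C9 and C10 of the bridge. Intramolecular McMurry coupling (TiCl3(DME)1.5, Zn–Cu couple, DME, reflux, syringe-pump addition) would then join these two carbons on low-valent titanium, where large rings close readily, and comes back to the route at macrocycle 15.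

Step 6. Slow C–O bond formation at copper with the ortho-benzyloxy phenoxide may let hydrodebromination of the aryl bromide and base-induced olefin migration at 100 °C take over. The fallback sets out from bromide 13. Bromine–lithium exchange (n-BuLi, THF, −78 °C) gives [3-(benzyloxy)-5-(hex-5-en-1-yl)phenyl]lithium F2, and quenching with B(OiPr)3 followed by aqueous HCl gives [3-(benzyloxy)-5-(hex-5-en-1-yl)phenyl]boronic acid F3. Chan–Lam coupling of this acid with phenol 8 (Cu(OAc)2, pyridine, 4 Å molecular sieves, CH2Cl2, air, rt) forms the diaryl ether oxidatively at room temperature and comes back to the route at diene 14.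

Step 3. Insertion of zerovalent palladium into the hindered, electron-rich bromide of the phenoxide may be slow, so that protodeboronation and β-hydride elimination consume the alkylborane. The fallback sets out from dibromide 2 by way of aryllithium 3, made as in step 2. Alkylation of 3 with commercial 10-bromodec-1-ene (THF/DMPU, −78 to 0 °C) should give 2,5-bis(benzyloxy)-1-bromo-3-(dec-9-en-1-yl)benzene F4. A second bromine–lithium exchange (n-BuLi, THF, −78 °C) gives [2,5-bis(benzyloxy)-3-(dec-9-en-1-yl)phenyl]lithium F5, and B(OMe)3 gives dimethyl [2,5-bis(benzyloxy)-3-(dec-9-en-1-yl)phenyl]boronate F6. Oxidation with AcOH/H2O2 comes back to the route at phenol 8, without any palladium step on ring B.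

**Further compounds**

F1 | step 7 | 9-{2,5-bis(benzyloxy)-3-[3-(benzyloxy)-5-(5-oxopentyl)phenoxy]phenyl}nonanal | O=CCCCCc1cc(OCc2ccccc2)cc(Oc2cc(OCc3ccccc3)cc(CCCCCCCCC=O)c2OCc2ccccc2)c1
F2 | step 6 | [3-(benzyloxy)-5-(hex-5-en-1-yl)phenyl]lithium | [Li]c1cc(CCCCC=C)cc(OCc2ccccc2)c1
F3 | step 6 | [3-(benzyloxy)-5-(hex-5-en-1-yl)phenyl]boronic acid | OB(O)c1cc(CCCCC=C)cc(OCc2ccccc2)c1
F4 | step 3 | 2,5-bis(benzyloxy)-1-bromo-3-(dec-9-en-1-yl)benzene | Brc1cc(OCc2ccccc2)cc(CCCCCCCCC=C)c1OCc1ccccc1
F5 | step 3 | [2,5-bis(benzyloxy)-3-(dec-9-en-1-yl)phenyl]lithium | [Li]c1cc(OCc2ccccc2)cc(CCCCCCCCC=C)c1OCc1ccccc1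
F6 | step 3 | dimethyl [2,5-bis(benzyloxy)-3-(dec-9-en-1-yl)phenyl]boronate | COB(OC)c1cc(OCc2ccccc2)cc(CCCCCCCCC=C)c1OCc1ccccc1
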